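**Strategy.** Atom labels follow the isochromene core (C1, O2, C3, C4, C4a, C5–C8, C8a). The plan rests on the tertiary α-ketol C6(=O)–C7(OH)(CH3) of the carbocycle C4a–C5–C6–C7–C8–C8a, read as the product of an acyloin (α-ketol) shift in a 1-acetylcyclopent-2-en-1-ol. In one operation the C6–C8 bond migrates to the acetyl carbon. This enlarges the five-membered ring to the cyclohexenone, creates the C7 carbinol centre from the C6 carbinol and unveils the enynone needed for pyran closure. The precursor is a trans-disubstituted cyclopentenol carrying the complete dienyne chain at C4a. It derives from (R)-4-silyloxycyclopentenone, whose bought stereocentre (C8) relays C8a, C6 and C7.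

Key step: step 9

Remark: (R)-4-[(tert-butyldimethylsilyl)oxy]cyclopent-2-en-1-one, (triisopropylsiloxy)methyl chloride and diethyl [3-(trimethylsilyl)prop-2-yn-1-yl]phosphonate are assumed to be purchasable; the labels C1–C8a are used for the corresponding atoms of the monocyclic intermediates as well.

Step 1
Reactants: 1 (S)-2-methylbutan-1-ol
Product: 3 ethyl (2E,4S)-2,4-dimethylhex-2-enoate, via (S)-2-methylbutanal 2 (not isolated)
Conditions: TEMPO (cat.), PhI(OAc)2, CH2Cl2, 0 °C to rt; then Ph3P=C(CH3)CO2Et, rt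
Reagents that add atoms: ethyl 2-(triphenylphosphoranylidene)propanoate, CCOC(=O)C(C)=P(c1ccccc1)(c1ccccc1)c1ccccc1
Why: The oxidation stops at the aldehyde, which is trapped at once by the stabilized ylide (Wittig olefination, E-selective), so the epimerizable α-centre of 2 is never stored or exposed to strong base.

Step 2
Reactants: 3 ethyl (2E,4S)-2,4-dimethylhex-2-enoate
Product: 4 (2E,4S)-2,4-dimethylhex-2-en-1-ol
Conditions: iBu2AlH, CH2Cl2, −78 °C; aq. sodium potassium tartrate
Reagents that add atoms: none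
Why: 1,2-Reduction of the enoate by the aluminium hydride should give the allylic alcohol without touching the trisubstituted alkene or the allylic stereocentre.

Step 3
Reactants: 4 (2E,4S)-2,4-dimethylhex-2-en-1-ol
Product: 5 (2E,4S)-2,4-dimethylhex-2-enal
Conditions: MnO2, CH2Cl2, rt
Reagents that add atoms: none
Why: MnO2 oxidizes allylic alcohols selectively to enals under neutral conditions, so the alkene geometry should be kept.

Step 4
Reactants: 5 (2E,4S)-2,4-dimethylhex-2-enal
Product: 7 (3E,5E,7S)-5,7-dimethylnona-3,5-dien-1-yne, via silylated dienyne 6 (not isolated)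
Conditions: (EtO)2P(O)CH2C≡CSiMe3, LiN(SiMe3)2, THF, −78 to 0 °C; then K2CO3 (cat.), MeOH, rt
Reagents that add atoms: diethyl [3-(trimethylsilyl)prop-2-yn-1-yl]phosphonate, CCOP(=O)(CC#C[Si](C)(C)C)OCC
Why: Horner–Wadsworth–Emmons olefination with the lithiated propargylic phosphonate should give the E-enyne, and methanolysis of the alkynyl C–Si bond in the same flask frees the terminal alkyne.

Step 5
Reactants: 8 (R)-4-[(tert-butyldimethylsilyl)oxy]cyclopent-2-en-1-one
Product: 10 (4S,5R)-4-[(tert-butyldimethylsilyl)oxy]-5-{[(triisopropylsilyl)oxy]methyl}cyclopent-2-en-1-one (trans), via lithium enolate 9 (not isolated)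
Conditions: LiN(iPr)2, THF, −78 °C; then iPr3SiOCH2Cl, −78 °C
Reagents that add atoms: (triisopropylsiloxy)methyl chloride, ClCO[Si](C(C)C)(C(C)C)C(C)C
Why: Kinetic deprotonation gives the cross-conjugated enolate, which the reactive α-chloro ether alkylates anti to the adjacent silyloxy group (enolate alkylation, 1,2-induction), setting the trans relation of the future C8 oxygen and C8a carbon; β-loss of silanolate is slow at −78 °C because it would give a cyclopentadienone.

Step 6
Reactants: 7 (3E,5E,7S)-5,7-dimethylnona-3,5-dien-1-yne; 10 (4S,5R)-4-[(tert-butyldimethylsilyl)oxy]-5-{[(triisopropylsilyl)oxy]methyl}cyclopent-2-en-1-one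
Product: 12 (1S,4S,5R)-4-[(tert-butyldimethylsilyl)oxy]-1-[(3E,5E,7S)-5,7-dimethylnona-3,5-dien-1-yn-1-yl]-5-{[(triisopropylsilyl)oxy]methyl}cyclopent-2-en-1-ol, via lithium acetylide 11 (not isolated)
Conditions: 7, n-BuLi, THF, −78 °C; then 10, −78 °C; then H2O
Reagents that add atoms: none
Why: The lithium acetylide adds 1,2 to the enone carbonyl (acetylide addition) and brings in the whole side chain; the configuration of the new carbinol (drawn as the expected major epimer) is irrelevant because this carbon becomes sp2 in step 7.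

Step 7
Reactants: 12 (1S,4S,5R)-4-[(tert-butyldimethylsilyl)oxy]-1-[(3E,5E,7S)-5,7-dimethylnona-3,5-dien-1-yn-1-yl]-5-{[(triisopropylsilyl)oxy]methyl}cyclopent-2-en-1-ol
Product: 13 (4R,5R)-5-[(tert-butyldimethylsilyl)oxy]-3-[(3E,5E,7S)-5,7-dimethylnona-3,5-dien-1-yn-1-yl]-4-{[(triisopropylsilyl)oxy]methyl}cyclopent-2-en-1-one
Conditions: pyridinium chlorochromate [C5H5NH][CrO3Cl], NaOAc, 4 Å molecular sieves, CH2Cl2, rt
Reagents that add atoms: none
Why: Chromate ester formation, [3,3]-shift to the allylic terminus and oxidation (Babler–Dauben oxidative transposition) should move the oxygen to the future C6 and bring the ring alkene into conjugation with the alkyne.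

Step 8
Reactants: 13 (4R,5R)-5-[(tert-butyldimethylsilyl)oxy]-3-[(3E,5E,7S)-5,7-dimethylnona-3,5-dien-1-yn-1-yl]-4-{[(triisopropylsilyl)oxy]methyl}cyclopent-2-en-1-one
Product: 15 1-[(1S,4R,5R)-5-[(tert-butyldimethylsilyl)oxy]-3-[(3E,5E,7S)-5,7-dimethylnona-3,5-dien-1-yn-1-yl]-1-hydroxy-4-{[(triisopropylsilyl)oxy]methyl}cyclopent-2-en-1-yl]ethan-1-one, via enol ether 14 (not isolated)
Conditions: CH2=CHOEt, t-BuLi, THF, −78 to 0 °C; then 13, −78 °C; then 1 M aq. HCl, THF, 0 °C
Reagents that add atoms: ethyl vinyl ether, C=COCC; water, O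
Why: 1-Ethoxyvinyllithium (acyl anion equivalent) adds 1,2 to the ketone from the face anti to the silyloxy group on the neighbouring carbon, so the new C6 hydroxyl is cis to O–C8, and mild hydrolysis of the enol ether unveils the methyl ketone.

Step 9
Reactants: 15 1-[(1S,4R,5R)-5-[(tert-butyldimethylsilyl)oxy]-3-[(3E,5E,7S)-5,7-dimethylnona-3,5-dien-1-yn-1-yl]-1-hydroxy-4-{[(triisopropylsilyl)oxy]methyl}cyclopent-2-en-1-yl]ethan-1-one
Product: 16 (4R,5R,6R)-5-[(tert-butyldimethylsilyl)oxy]-3-[(3E,5E,7S)-5,7-dimethylnona-3,5-dien-1-yn-1-yl]-6-hydroxy-6-methyl-4-{[(triisopropylsilyl)oxy]methyl}cyclohex-2-en-1-one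
Conditions: Al(OtBu)3, toluene, 80 to 110 °C; aq. sodium potassium tartrate
Reagents that add atoms: none
Why: The aluminium alkoxide of the C6 carbinol chelates the acetyl oxygen, holding C=O syn to C6–O, and the C6–C8 bond then shifts suprafacially to the acetyl carbon C7 while C6–O becomes the ring ketone (α-ketol or acyloin rearrangement; closest precedent is the Lewis-acid ring enlargement of 1-acylcycloalkanols, as in the D-homoannulation of 17-hydroxy-20-oxo steroids). No ring is closed by cyclization: the cyclopentene C4a–C5–C6–C8–C8a is enlarged to the cyclohexenone C4a–C5–C6–C7–C8–C8a by insertion of C7 through this 1,2-shift. C8 migrates with retention and C8a is untouched, and the new C7 centre is dictated by C6: with the acetyl group trans to O–C8 and its carbonyl held syn to the C6 oxygen, C8 reaches only the carbonyl face that leaves C7–OH cis to the C8 oxygen and the methyl group trans, that is (7R). The step needs migration of C8 and not of the vinylic C5; this should be secured by the oxygen lone pair on C8 (heteroatom-bearing carbons migrate well in Lewis-acid ketol shifts), by the smaller clash of the acetyl methyl with H–C5 than with C8 in the chelate, and by the fact that only C8 migration puts the new ketone in conjugation with the C5=C4a enyne, which makes it the irreversible exit of an otherwise reversible manifold (a C5-shifted ketol can return to 15 under the same conditions). The silyl ether on O–C8 blocks retro-aldol opening, and the non-acidic aluminium alkoxide medium avoids ionization of the allylic carbinol.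

Step 10
Reactants: 16 (4R,5R,6R)-5-[(tert-butyldimethylsilyl)oxy]-3-[(3E,5E,7S)-5,7-dimethylnona-3,5-dien-1-yn-1-yl]-6-hydroxy-6-methyl-4-{[(triisopropylsilyl)oxy]methyl}cyclohex-2-en-1-one
Product: 18 (7R,8R,8aR)-3-[(1E,3E,5S)-3,5-dimethylhepta-1,3-dien-1-yl]-7,8-dihydroxy-7-methyl-8,8a-dihydro-1H-isochromen-6(7H)-one, via triol 17 (not isolated)
Conditions: HF·pyridine, pyridine, THF, 0 °C to rt; then AgOTf (cat.), CH2Cl2, rt
Reagents that add atoms: none
Why: Buffered HF removes both silyl groups without the base that would open the β-hydroxy ketone by retro-aldol, and monovalent silver then triggers 6-endo-dig attack of the primary hydroxyl on the alkyne carbon remote from the ring, the δ-position of the enynone, closing the pyran as the conjugated dienone (alkynol cycloisomerization, oxa-conjugate addition); attack by the secondary hydroxyl would need a bridgehead alkene.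

Step 11
Reactants: 18 (7R,8R,8aR)-3-[(1E,3E,5S)-3,5-dimethylhepta-1,3-dien-1-yl]-7,8-dihydroxy-7-methyl-8,8a-dihydro-1H-isochromen-6(7H)-one
Product: 19 (7R,8R,8aR)-3-[(1E,3E,5S)-3,5-dimethylhepta-1,3-dien-1-yl]-7-hydroxy-7-methyl-6-oxo-6,7,8,8a-tetrahydro-1H-isochromen-8-yl acetate
Conditions: Ac2O, pyridine, DMAP (cat.), CH2Cl2, 0 °C
Reagents that add atoms: acetic anhydride, CC(=O)OC(C)=O
Why: Under these mild conditions the secondary C8 hydroxyl should be acylated while the tertiary C7 hydroxyl next to the ketone stays free (chemoselective O-acylation), and the weak base should not trigger vinylogous elimination of the new acetate.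

**Compound list**

1 | (S)-2-methylbutan-1-ol | CC[C@H](C)CO | starting material
2 | (S)-2-methylbutanal | CC[C@H](C)C=O | intermediate
3 | ethyl (2E,4S)-2,4-dimethylhex-2-enoate | CC[C@H](C)/C=C(C)/C(=O)OCC | intermediate
4 | (2E,4S)-2,4-dimethylhex-2-en-1-ol | CC[C@H](C)/C=C(C)/CO | intermediate
5 | (2E,4S)-2,4-dimethylhex-2-enal | CC[C@H](C)/C=C(C)/C=O | intermediate
6 | trimethyl[(3E,5E,7S)-5,7-dimethylnona-3,5-dien-1-yn-1-yl]silane | CC[C@H](C)/C=C(C)/C=C/C#C[Si](C)(C)C | intermediate
7 | (3E,5E,7S)-5,7-dimethylnona-3,5-dien-1-yne | CC[C@H](C)/C=C(C)/C=C/C#C | intermediate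
8 | (R)-4-[(tert-butyldimethylsilyl)oxy]cyclopent-2-en-1-one | O=C1C=C[C@H](O[Si](C)(C)C(C)(C)C)C1 | starting material
9 | lithium (3S)-3-[(tert-butyldimethylsilyl)oxy]cyclopenta-1,4-dien-1-olate (cross-conjugated enolate of 8) | [Li+].[O-]C1=C[C@@H](O[Si](C)(C)C(C)(C)C)C=C1 | intermediate
10 | (4S,5R)-4-[(tert-butyldimethylsilyl)oxy]-5-{[(triisopropylsilyl)oxy]methyl}cyclopent-2-en-1-one | O=C1C=C[C@H](O[Si](C)(C)C(C)(C)C)[C@H]1CO[Si](C(C)C)(C(C)C)C(C)C | intermediate
11 | lithium (3E,5E,7S)-5,7-dimethylnona-3,5-dien-1-yn-1-ide | [Li+].[C-]#C/C=C/C(C)=C/[C@@H](C)CC | intermediate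
12 | (1S,4S,5R)-4-[(tert-butyldimethylsilyl)oxy]-1-[(3E,5E,7S)-5,7-dimethylnona-3,5-dien-1-yn-1-yl]-5-{[(triisopropylsilyl)oxy]methyl}cyclopent-2-en-1-ol | O[C@@]1(C#C/C=C/C(C)=C/[C@@H](C)CC)C=C[C@H](O[Si](C)(C)C(C)(C)C)[C@H]1CO[Si](C(C)C)(C(C)C)C(C)C | intermediate
13 | (4R,5R)-5-[(tert-butyldimethylsilyl)oxy]-3-[(3E,5E,7S)-5,7-dimethylnona-3,5-dien-1-yn-1-yl]-4-{[(triisopropylsilyl)oxy]methyl}cyclopent-2-en-1-one | O=C1C=C(C#C/C=C/C(C)=C/[C@@H](C)CC)[C@H](CO[Si](C(C)C)(C(C)C)C(C)C)[C@H]1O[Si](C)(C)C(C)(C)C | intermediate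
14 | (1S,4R,5R)-5-[(tert-butyldimethylsilyl)oxy]-3-[(3E,5E,7S)-5,7-dimethylnona-3,5-dien-1-yn-1-yl]-1-(1-ethoxyvinyl)-4-{[(triisopropylsilyl)oxy]methyl}cyclopent-2-en-1-ol | C=C(OCC)[C@]1(O)C=C(C#C/C=C/C(C)=C/[C@@H](C)CC)[C@H](CO[Si](C(C)C)(C(C)C)C(C)C)[C@H]1O[Si](C)(C)C(C)(C)C | intermediate
15 | 1-[(1S,4R,5R)-5-[(tert-butyldimethylsilyl)oxy]-3-[(3E,5E,7S)-5,7-dimethylnona-3,5-dien-1-yn-1-yl]-1-hydroxy-4-{[(triisopropylsilyl)oxy]methyl}cyclopent-2-en-1-yl]ethan-1-one | CC(=O)[C@]1(O)C=C(C#C/C=C/C(C)=C/[C@@H](C)CC)[C@H](CO[Si](C(C)C)(C(C)C)C(C)C)[C@H]1O[Si](C)(C)C(C)(C)C | intermediate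
16 | (4R,5R,6R)-5-[(tert-butyldimethylsilyl)oxy]-3-[(3E,5E,7S)-5,7-dimethylnona-3,5-dien-1-yn-1-yl]-6-hydroxy-6-methyl-4-{[(triisopropylsilyl)oxy]methyl}cyclohex-2-en-1-one | CC[C@H](C)/C=C(C)/C=C/C#CC1=CC(=O)[C@](C)(O)[C@H](O[Si](C)(C)C(C)(C)C)[C@H]1CO[Si](C(C)C)(C(C)C)C(C)C | intermediate
17 | (4R,5R,6R)-3-[(3E,5E,7S)-5,7-dimethylnona-3,5-dien-1-yn-1-yl]-5,6-dihydroxy-4-(hydroxymethyl)-6-methylcyclohex-2-en-1-one | CC[C@H](C)/C=C(C)/C=C/C#CC1=CC(=O)[C@](C)(O)[C@H](O)[C@H]1CO | intermediate
18 | (7R,8R,8aR)-3-[(1E,3E,5S)-3,5-dimethylhepta-1,3-dien-1-yl]-7,8-dihydroxy-7-methyl-8,8a-dihydro-1H-isochromen-6(7H)-one | CC[C@H](C)/C=C(C)/C=C/C1=CC2=CC(=O)[C@](C)(O)[C@H](O)[C@H]2CO1 | intermediate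
19 | (7R,8R,8aR)-3-[(1E,3E,5S)-3,5-dimethylhepta-1,3-dien-1-yl]-7-hydroxy-7-methyl-6-oxo-6,7,8,8a-tetrahydro-1H-isochromen-8-yl acetate | CC[C@H](C)/C=C(C)/C=C/C1=CC2=CC(=O)[C@](C)(O)[C@H](OC(C)=O)[C@H]2CO1 | target

**Count.** Total: 11 steps. Longest linear sequence: 10 steps (steps 1–4, then 6–11).

**Steps most likely to fail**

Step 9. The wrong ring bond may shift (the vinylic C5 in place of C8), or the silyl group may wander from O–C8 to the aluminium alkoxide and open the way to retro-aldol cleavage. The fallback removes the alkene from the competition by a temporary change of oxidation level; it sets out from 13 and comes back at 16. Conjugate reduction of 13 with [(Ph3P)CuH]6 would give the saturated ketone F1 (epimers at the alkynyl-bearing carbon, which is erased later). Addition of 1-ethoxyvinyllithium as in step 8 would give the enol ether F2 and, after mild acid hydrolysis, the saturated ketol F3. With both ring neighbours of the carbinol now sp3, the Al(OtBu)3-mediated ketol shift should be governed by the oxygen-bearing C8 and give the saturated hydroxy ketone F4. Dehydrogenation with IBX at the only enolizable position, C5, would then restore the enynone 16.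

Step 5. The enolate may lose silanolate by β-elimination, be alkylated on oxygen, or be alkylated twice. The fallback replaces the basic enolate by a neutral silyl enol ether; it sets out from 8 and comes back at 10. Soft enolization of 8 with Me3SiOTf and Et3N would give the 2-silyloxydiene F5. This would be alkylated with the same chloromethyl ether under ZnBr2 catalysis (Mukaiyama-type alkylation through the oxocarbenium ion, again anti to the silyloxy group) to give 10.

Step 7. The tertiary propargylic-allylic alcohol may ionize under the acidic chromium reagent, leading to elimination or loss of a silyl group instead of the [3,3]-shift. The fallback separates transposition from oxidation; it sets out from 12 and comes back at 13. Redox-neutral 1,3-transposition of 12 catalysed by Ph3SiOReO3, driven by conjugation of the new alkene with the alkyne, would give the secondary allylic alcohol F6 (either carbinol epimer serves). Oxidation with MnO2 would then give 13.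

Further compounds
F1 | step 9 | (2R,3R)-2-[(tert-butyldimethylsilyl)oxy]-4-[(3E,5E,7S)-5,7-dimethylnona-3,5-dien-1-yn-1-yl]-3-{[(triisopropylsilyl)oxy]methyl}cyclopentan-1-one (epimers at C4) | O=C1CC(C#C/C=C/C(C)=C/[C@@H](C)CC)[C@H](CO[Si](C(C)C)(C(C)C)C(C)C)[C@H]1O[Si](C)(C)C(C)(C)C
F2 | step 9 | (1S,2R,3R)-2-[(tert-butyldimethylsilyl)oxy]-4-[(3E,5E,7S)-5,7-dimethylnona-3,5-dien-1-yn-1-yl]-1-(1-ethoxyvinyl)-3-{[(triisopropylsilyl)oxy]methyl}cyclopentan-1-ol (epimers at C4) | C=C(OCC)[C@]1(O)CC(C#C/C=C/C(C)=C/[C@@H](C)CC)[C@H](CO[Si](C(C)C)(C(C)C)C(C)C)[C@H]1O[Si](C)(C)C(C)(C)C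
F3 | step 9 | 1-[(1S,2R,3R)-2-[(tert-butyldimethylsilyl)oxy]-4-[(3E,5E,7S)-5,7-dimethylnona-3,5-dien-1-yn-1-yl]-1-hydroxy-3-{[(triisopropylsilyl)oxy]methyl}cyclopentyl]ethan-1-one (epimers at C4) | CC(=O)[C@]1(O)CC(C#C/C=C/C(C)=C/[C@@H](C)CC)[C@H](CO[Si](C(C)C)(C(C)C)C(C)C)[C@H]1O[Si](C)(C)C(C)(C)C
F4 | step 9 | (2R,3R,4R)-3-[(tert-butyldimethylsilyl)oxy]-5-[(3E,5E,7S)-5,7-dimethylnona-3,5-dien-1-yn-1-yl]-2-hydroxy-2-methyl-4-{[(triisopropylsilyl)oxy]methyl}cyclohexan-1-one (epimers at C5) | O=C1CC(C#C/C=C/C(C)=C/[C@@H](C)CC)[C@H](CO[Si](C(C)C)(C(C)C)C(C)C)[C@@H](O[Si](C)(C)C(C)(C)C)[C@@]1(C)O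
F5 | step 5 | (S)-tert-butyldimethyl{[4-(trimethylsilyloxy)cyclopenta-2,4-dien-1-yl]oxy}silane | C[Si](C)(C)OC1=C[C@@H](O[Si](C)(C)C(C)(C)C)C=C1
F6 | step 7 | (4R,5R)-5-[(tert-butyldimethylsilyl)oxy]-3-[(3E,5E,7S)-5,7-dimethylnona-3,5-dien-1-yn-1-yl]-4-{[(triisopropylsilyl)oxy]methyl}cyclopent-2-en-1-ol (carbinol epimers) | OC1C=C(C#C/C=C/C(C)=C/[C@@H](C)CC)[C@H](CO[Si](C(C)C)(C(C)C)C(C)C)[C@H]1O[Si](C)(C)C(C)(C)C
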